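**Strategy.** The route rests on disconnecting the C9–C9a bond. This bond joins the acetoxy-bearing carbon of the seven-membered ring to the arene carbon that lies para to the central (C3) methoxy group and next to C4a, the arene carbon carrying benzylic C5. No other free arene carbon can be reached by a chain anchored at C5. One intramolecular Friedel–Crafts acylation therefore forms this bond and closes the seven-membered ring with tether-enforced regiochemistry, before any acid-labile dienone exists. Its precursor is an open-chain 2-aryl-4,5-dimethyladipic acid derivative: free chain acid, both methyl stereocentres taken from (2S,3S)-2,3-dimethylsuccinic acid, and the benzylic carboxyl carbon held as a nitrile that later becomes the aldehyde for spiro-annulation.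

Key step: step 6

Remark on the chemistry: enantiopure (2S,3S)-2,3-dimethylsuccinic acid, 2,3,4-trimethoxyphenylacetonitrile, N,2-dimethoxy-N-methylacetamide and methyl vinyl ether are assumed purchasable; benzo[7]annulene numbering is used (methoxy groups at C2–C4, benzylic carbon C5, carbinol carbon C9; spiro ring primed, C1' spiro, C4' carbonyl); C5 is carried as an epimer mixture because it ends as a non-stereogenic spiro carbon; the change of descriptor from S in the diacid to R at C7 is a priority effect only, no centre is inverted.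

**Route**

Step 1
Reactants: 1 (2S,3S)-2,3-dimethylsuccinic acid
Product: 2 (2S,3S)-2,3-dimethylbutane-1,4-diol
Conditions: BH3·SMe2 (2.5 equiv), THF, 0 °C → rt; MeOH quench
Reagents that add atoms: none
Why: Borane reduces both carboxylic acids through acyloxyboranes without enolisation (carboxylic acid reduction), so the two methyl-bearing stereocentres should pass unchanged.

Step 2
Reactants: 2 (2S,3S)-2,3-dimethylbutane-1,4-diol
Product: 3 (3S,4S)-3,4-dimethyloxolan-2-one (trans-lactone)
Conditions: TEMPO (0.1 equiv), PhI(OAc)2 (2.4 equiv), CH2Cl2, rt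
Reagents that add atoms: none
Why: Oxoammonium oxidation of one primary alcohol, lactol formation and a second oxidation (TEMPO-mediated oxidative lactonisation of a 1,4-diol) should give the lactone, and because 2 is C2-symmetric either hydroxyl leads to the same trans product.

Step 3
Reactants: 3 (3S,4S)-3,4-dimethyloxolan-2-one
Product: 4 methyl (2S,3S)-4-bromo-2,3-dimethylbutanoate
Conditions: HBr (g, saturated), MeOH, 0 °C → rt
Reagents that add atoms: hydrogen bromide, Br; methanol, CO
Why: Bromide opens the protonated lactone at the unhindered CH2–O carbon (SN2 opening of a γ-lactone) and the liberated acid is esterified in the acidic methanol (Fischer esterification), a sequence that touches neither stereocentre.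

Step 4
Reactants: 5 2,3,4-trimethoxyphenylacetonitrile; 4 methyl (2S,3S)-4-bromo-2,3-dimethylbutanoate
Product: 6 methyl (2S,3R)-5-cyano-2,3-dimethyl-5-(2,3,4-trimethoxyphenyl)pentanoate (both C5 epimers)
Conditions: 5 (1.1 equiv), NaN(SiMe3)2 (1.0 equiv), THF, −78 °C; then 4 (1.0 equiv), DMPU, Bu4NI (0.1 equiv), −78 °C → rt
Reagents that add atoms: none
Why: The sodium salt of the benzylic nitrile is a soft, unhindered carbon nucleophile that should displace the primary bromide (SN2 alkylation of an arylacetonitrile anion, helped by in situ iodide exchange) while being too weak a base to enolise the ester, so the α-methyl centre is kept and the new benzylic centre, which is later destroyed, may form as either epimer.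

Step 5
Reactants: 6 methyl (2S,3R)-5-cyano-2,3-dimethyl-5-(2,3,4-trimethoxyphenyl)pentanoate
Product: 7 (2S,3R)-5-cyano-2,3-dimethyl-5-(2,3,4-trimethoxyphenyl)pentanoic acid (both C5 epimers)
Conditions: LiOH·H2O (3 equiv), THF/MeOH/H2O, rt; then 1 M HCl to pH 3
Reagents that add atoms: lithium hydroxide, [Li+].[OH-]
Why: Hydroxide cleaves the methyl ester by acyl substitution (saponification) under conditions that leave a nitrile untouched, so the two carboxyl-level carbons are told apart without orthogonal esters.

Step 6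
Reactants: 7 (2S,3R)-5-cyano-2,3-dimethyl-5-(2,3,4-trimethoxyphenyl)pentanoic acid
Product: 9 (7R,8S)-2,3,4-trimethoxy-7,8-dimethyl-9-oxo-6,7,8,9-tetrahydro-5H-benzo[7]annulene-5-carbonitrile (both C5 epimers), via acid chloride 8 (not isolated)
Conditions: (COCl)2 (1.5 equiv), DMF (cat.), CH2Cl2, 0 °C → rt; evaporate; then added over 4 h to SnCl4 (3 equiv), CH2Cl2 (5 mM final), 0 °C → rt
Reagents that add atoms: none
Why: SnCl4 ionises acid chloride 8 to an acylium ion that attacks the arene carbon next to the one carrying the benzylic carbon, and the arenium ion loses a proton to give the aryl ketone; this is an intramolecular Friedel–Crafts acylation of the Haworth benzosuberone type. The seven-membered carbocycle closes by ortho-annulation: an arene π-bond that becomes endocyclic attacks the sp-hybridised acylium carbon, whose C≡O bond stays outside the ring (7-exo-dig at the acylium). No stereocentre is formed; C7 and C8 come from 1, C8 now lies α to the ketone and is expected to rest trans-diequatorial to C7 even if it enolises, and C5 is deliberately left as an epimer mixture. The selectivity needed is regiochemical, attack at the moderately activated carbon para to the central methoxy group and not intermolecular attack at the more electron-rich free carbon ortho to the 4-methoxy group. The five-atom tether reaches only the former, slow addition keeps free acylating agent scarce, and the cyclised ketone is deactivated as its SnCl4 complex. The nitrile is inert to the acylium ion and no dienone is present yet, so the acidic medium has nothing to rearrange.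

Step 7
Reactants: 9 (7R,8S)-2,3,4-trimethoxy-7,8-dimethyl-9-oxo-6,7,8,9-tetrahydro-5H-benzo[7]annulene-5-carbonitrile
Product: 10 (7R,8S,9R)-9-hydroxy-2,3,4-trimethoxy-7,8-dimethyl-6,7,8,9-tetrahydro-5H-benzo[7]annulene-5-carbonitrile
Conditions: (S)-2-methyl-CBS-oxazaborolidine (0.5 equiv), BH3·SMe2 (0.7 equiv), THF, −20 °C; MeOH quench
Reagents that add atoms: none
Why: In the CBS reduction the oxazaborolidine–borane complex binds the aryl ketone with the arene as the large group and the (S)-catalyst delivers hydride to the face that gives the (R)-carbinol, i.e. hydroxyl trans to the C8 methyl, so C9 is set by reagent control while the nitrile is not reduced by borane at this temperature.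

Step 8
Reactants: 10 (7R,8S,9R)-9-hydroxy-2,3,4-trimethoxy-7,8-dimethyl-6,7,8,9-tetrahydro-5H-benzo[7]annulene-5-carbonitrile
Product: 11 (7R,8S,9R)-9-(tert-butyldimethylsilyloxy)-2,3,4-trimethoxy-7,8-dimethyl-6,7,8,9-tetrahydro-5H-benzo[7]annulene-5-carbonitrile
Conditions: t-BuMe2SiOTf (1.3 equiv), 2,6-lutidine (2 equiv), CH2Cl2, −78 → 0 °C
Reagents that add atoms: tert-butyldimethylsilyl triflate, CC(C)(C)[Si](C)(C)OS(=O)(=O)C(F)(F)F
Why: The silyl triflate with a hindered pyridine base silylates the secondary benzylic alcohol on oxygen (silyl ether formation) without ionising the C9–O bond, giving a group that survives hydride, hydroxide and amide bases.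

Step 9
Reactants: 11 (7R,8S,9R)-9-(tert-butyldimethylsilyloxy)-2,3,4-trimethoxy-7,8-dimethyl-6,7,8,9-tetrahydro-5H-benzo[7]annulene-5-carbonitrile
Product: 12 (7R,8S,9R)-9-(tert-butyldimethylsilyloxy)-2,3,4-trimethoxy-7,8-dimethyl-6,7,8,9-tetrahydro-5H-benzo[7]annulene-5-carbaldehyde (both C5 epimers)
Conditions: i-Bu2AlH (1.5 equiv), toluene, −78 → −40 °C; then aq. citric acid (pH 4), 0 °C
Reagents that add atoms: water, O
Why: One hydride adds to the nitrile to give an N-aluminio imine that is stable at low temperature and is hydrolysed to the aldehyde on mildly acidic work-up (partial reduction of a nitrile), the silyl and aryl ethers being inert.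

Step 10
Reactants: 13 N,2-dimethoxy-N-methylacetamide; 14 methyl vinyl ether
Product: 16 1,3-dimethoxybut-3-en-2-one, via 1-methoxyvinyllithium 15 (not isolated)
Conditions: 14 (3 equiv), t-BuLi (1.2 equiv), THF, −78 → 0 °C; then 13 (1.0 equiv), −78 → 0 °C; aq. NH4Cl
Reagents that add atoms: none
Why: Deprotonation of the vinyl ether at its α-carbon gives a vinyllithium that adds once to the N-methoxy-N-methylamide, the chelated tetrahedral adduct collapsing to the ketone only on work-up (Weinreb ketone synthesis), which delivers the α-methoxy enone with a methoxymethyl group on the other side.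

Step 11
Reactants: 12 (7R,8S,9R)-9-(tert-butyldimethylsilyloxy)-2,3,4-trimethoxy-7,8-dimethyl-6,7,8,9-tetrahydro-5H-benzo[7]annulene-5-carbaldehyde; 16 1,3-dimethoxybut-3-en-2-one
Product: 19 (7R,8S,9R)-9-(tert-butyldimethylsilyloxy)-2,3,3',4,5'-pentamethoxy-7,8-dimethyl-6,7,8,9-tetrahydrospiro[benzo[7]annulene-5,1'-cyclohex[2]en]-4'-one (mixture at C5 and C5'), via Michael adduct 17 (not isolated), via aldol 18 (not isolated)
Conditions: 16 (1.5 equiv), KOH (0.3 equiv), degassed MeOH/THF, 0 °C → rt; then 50 °C
Reagents that add atoms: none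
Why: The α-aryl aldehyde enolate adds through its fully substituted carbon to the terminal CH2 of the enone (Michael addition), the methoxymethyl ketone enolate then closes the only six-membered aldol available onto the now non-enolisable aldehyde, and hydroxide eliminates water to the 2-methoxy enone (Robinson annulation); the stereocentres formed at C5 and C5' need no control because both are erased in step 12.

Step 12
Reactants: 19 (7R,8S,9R)-9-(tert-butyldimethylsilyloxy)-2,3,3',4,5'-pentamethoxy-7,8-dimethyl-6,7,8,9-tetrahydrospiro[benzo[7]annulene-5,1'-cyclohex[2]en]-4'-one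
Product: 21 (7R,8S,9R)-9-(tert-butyldimethylsilyloxy)-2,3,3',4,5'-pentamethoxy-7,8-dimethyl-6,7,8,9-tetrahydrospiro[benzo[7]annulene-5,1'-cyclohexa[2,5]dien]-4'-one, via selenide 20 (not isolated)
Conditions: LiN(SiMe3)2 (1.2 equiv), THF, −78 °C; PhSeCl (1.3 equiv); then H2O2 (30% aq.), pyridine, CH2Cl2, 0 °C → rt
Reagents that add atoms: none
Why: C5' is the only enolisable position (the γ-carbon is quaternary), so the lithium enolate is selenenylated there and the derived selenoxide undergoes syn-elimination towards the only β-hydrogens at C6' (selenoxide elimination), giving the cross-conjugated dienone without acid and turning C5 into a non-stereogenic spiro carbon.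

Step 13
Reactants: 21 (7R,8S,9R)-9-(tert-butyldimethylsilyloxy)-2,3,3',4,5'-pentamethoxy-7,8-dimethyl-6,7,8,9-tetrahydrospiro[benzo[7]annulene-5,1'-cyclohexa[2,5]dien]-4'-one
Product: 22 (7R,8S,9R)-9-hydroxy-2,3,3',4,5'-pentamethoxy-7,8-dimethyl-6,7,8,9-tetrahydrospiro[benzo[7]annulene-5,1'-cyclohexa[2,5]dien]-4'-one
Conditions: Bu4NF (2 equiv), AcOH (2 equiv), THF, 0 °C → rt
Reagents that add atoms: none
Why: Fluoride attacks silicon and releases the alcohol with the C9–O bond intact (silyl ether cleavage), the acetic acid buffer keeping the medium near neutral so that neither alkoxide addition to the dienone nor a dienone–phenol rearrangement is triggered.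

Step 14
Reactants: 22 (7R,8S,9R)-9-hydroxy-2,3,3',4,5'-pentamethoxy-7,8-dimethyl-6,7,8,9-tetrahydrospiro[benzo[7]annulene-5,1'-cyclohexa[2,5]dien]-4'-one
Product: 23 (7R,8S,9R)-2,3,3',4,5'-pentamethoxy-7,8-dimethyl-4'-oxo-6,7,8,9-tetrahydrospiro[benzo[7]annulene-5,1'-cyclohexa[2,5]dien]-9-yl acetate (CNP0143674.1)
Conditions: Ac2O (3 equiv), pyridine, DMAP (0.1 equiv), CH2Cl2, 0 °C → rt
Reagents that add atoms: acetic anhydride, CC(=O)OC(C)=O
Why: DMAP-catalysed O-acylation of the secondary benzylic alcohol proceeds with retention because the C9–O bond is never broken, and the basic, acid-free medium spares the dienone.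

**Compound list**

1 | (2S,3S)-2,3-dimethylsuccinic acid | OC(=O)[C@@H](C)[C@H](C)C(=O)O | starting material
2 | (2S,3S)-2,3-dimethylbutane-1,4-diol | OC[C@@H](C)[C@H](C)CO | intermediate
3 | (3S,4S)-3,4-dimethyloxolan-2-one | C[C@@H]1COC(=O)[C@H]1C | intermediate
4 | methyl (2S,3S)-4-bromo-2,3-dimethylbutanoate | BrC[C@@H](C)[C@H](C)C(=O)OC | intermediate
5 | 2,3,4-trimethoxyphenylacetonitrile | N#CCc1ccc(OC)c(OC)c1OC | starting material
6 | methyl (2S,3R)-5-cyano-2,3-dimethyl-5-(2,3,4-trimethoxyphenyl)pentanoate, C5 epimers | N#CC(C[C@@H](C)[C@H](C)C(=O)OC)c1ccc(OC)c(OC)c1OC | intermediate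
7 | (2S,3R)-5-cyano-2,3-dimethyl-5-(2,3,4-trimethoxyphenyl)pentanoic acid, C5 epimers | N#CC(C[C@@H](C)[C@H](C)C(=O)O)c1ccc(OC)c(OC)c1OC | intermediate
8 | (2S,3R)-5-cyano-2,3-dimethyl-5-(2,3,4-trimethoxyphenyl)pentanoyl chloride | N#CC(C[C@@H](C)[C@H](C)C(Cl)=O)c1ccc(OC)c(OC)c1OC | intermediate (not isolated)
9 | (7R,8S)-2,3,4-trimethoxy-7,8-dimethyl-9-oxo-6,7,8,9-tetrahydro-5H-benzo[7]annulene-5-carbonitrile, C5 epimers | N#CC1C[C@@H](C)[C@H](C)C(=O)c2cc(OC)c(OC)c(OC)c21 | intermediate
10 | (7R,8S,9R)-9-hydroxy-2,3,4-trimethoxy-7,8-dimethyl-6,7,8,9-tetrahydro-5H-benzo[7]annulene-5-carbonitrile | N#CC1C[C@@H](C)[C@H](C)[C@@H](O)c2cc(OC)c(OC)c(OC)c21 | intermediate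
11 | (7R,8S,9R)-9-(tert-butyldimethylsilyloxy)-2,3,4-trimethoxy-7,8-dimethyl-6,7,8,9-tetrahydro-5H-benzo[7]annulene-5-carbonitrile | N#CC1C[C@@H](C)[C@H](C)[C@@H](O[Si](C)(C)C(C)(C)C)c2cc(OC)c(OC)c(OC)c21 | intermediate
12 | (7R,8S,9R)-9-(tert-butyldimethylsilyloxy)-2,3,4-trimethoxy-7,8-dimethyl-6,7,8,9-tetrahydro-5H-benzo[7]annulene-5-carbaldehyde | O=CC1C[C@@H](C)[C@H](C)[C@@H](O[Si](C)(C)C(C)(C)C)c2cc(OC)c(OC)c(OC)c21 | intermediate
13 | N,2-dimethoxy-N-methylacetamide | COCC(=O)N(C)OC | starting material
14 | methyl vinyl ether | COC=C | starting material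
15 | 1-methoxyvinyllithium | [Li]C(=C)OC | intermediate (not isolated)
16 | 1,3-dimethoxybut-3-en-2-one | COCC(=O)C(=C)OC | intermediate
17 | (7R,8S,9R)-9-(tert-butyldimethylsilyloxy)-5-(2,4-dimethoxy-3-oxobutyl)-2,3,4-trimethoxy-7,8-dimethyl-6,7,8,9-tetrahydro-5H-benzo[7]annulene-5-carbaldehyde | O=CC1(CC(OC)C(=O)COC)C[C@@H](C)[C@H](C)[C@@H](O[Si](C)(C)C(C)(C)C)c2cc(OC)c(OC)c(OC)c21 | intermediate (not isolated)
18 | (7R,8S,9R)-9-(tert-butyldimethylsilyloxy)-2'-hydroxy-2,3,3',4,5'-pentamethoxy-7,8-dimethyl-6,7,8,9-tetrahydrospiro[benzo[7]annulene-5,1'-cyclohexan]-4'-one | COC1C(O)C2(CC(OC)C1=O)C[C@@H](C)[C@H](C)[C@@H](O[Si](C)(C)C(C)(C)C)c1cc(OC)c(OC)c(OC)c12 | intermediate (not isolated)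
19 | (7R,8S,9R)-9-(tert-butyldimethylsilyloxy)-2,3,3',4,5'-pentamethoxy-7,8-dimethyl-6,7,8,9-tetrahydrospiro[benzo[7]annulene-5,1'-cyclohex[2]en]-4'-one | COC1=CC2(CC(OC)C1=O)C[C@@H](C)[C@H](C)[C@@H](O[Si](C)(C)C(C)(C)C)c1cc(OC)c(OC)c(OC)c12 | intermediate
20 | 5'-(phenylselanyl) derivative of 19 | COC1=CC2(CC(OC)([Se]c3ccccc3)C1=O)C[C@@H](C)[C@H](C)[C@@H](O[Si](C)(C)C(C)(C)C)c1cc(OC)c(OC)c(OC)c12 | intermediate (not isolated)
21 | (7R,8S,9R)-9-(tert-butyldimethylsilyloxy)-2,3,3',4,5'-pentamethoxy-7,8-dimethyl-6,7,8,9-tetrahydrospiro[benzo[7]annulene-5,1'-cyclohexa[2,5]dien]-4'-one | COC1=CC2(C=C(OC)C1=O)C[C@@H](C)[C@H](C)[C@@H](O[Si](C)(C)C(C)(C)C)c1cc(OC)c(OC)c(OC)c12 | intermediate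
22 | (7R,8S,9R)-9-hydroxy-2,3,3',4,5'-pentamethoxy-7,8-dimethyl-6,7,8,9-tetrahydrospiro[benzo[7]annulene-5,1'-cyclohexa[2,5]dien]-4'-one | COC1=CC2(C=C(OC)C1=O)C[C@@H](C)[C@H](C)[C@@H](O)c1cc(OC)c(OC)c(OC)c12 | intermediate
23 | (7R,8S,9R)-2,3,3',4,5'-pentamethoxy-7,8-dimethyl-4'-oxo-6,7,8,9-tetrahydrospiro[benzo[7]annulene-5,1'-cyclohexa[2,5]dien]-9-yl acetate | COC1=CC2(C=C(OC)C1=O)C[C@@H](C)[C@H](C)[C@@H](OC(C)=O)c1cc(OC)c(OC)c(OC)c12 | target

**Totals.** Total step count: 14. Longest linear sequence: 13 (steps 1–9 and 11–14; step 10 is a one-step side branch).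

**Steps most likely to fail**

Step 6. The closure may stall because the attacked carbon is only moderately activated, or it may lose to intermolecular acylation at the more electron-rich free carbon of a second molecule. The fallback sets out from 7 and blocks that competing carbon. Bromination of 7 (NBS, MeCN, 0 °C) should go to the most electron-rich arene carbon, ortho to the 4-methoxy and para to the 2-methoxy group, and give (2S,3R)-5-(5-bromo-2,3,4-trimethoxyphenyl)-5-cyano-2,3-dimethylpentanoic acid F1. Treatment with (COCl)2 and catalytic DMF gives (2S,3R)-5-(5-bromo-2,3,4-trimethoxyphenyl)-5-cyano-2,3-dimethylpentanoyl chloride F2. Friedel–Crafts closure with AlCl3 in CH2Cl2, now possible only at the one remaining arene carbon, should give (7R,8S)-1-bromo-2,3,4-trimethoxy-7,8-dimethyl-9-oxo-6,7,8,9-tetrahydro-5H-benzo[7]annulene-5-carbonitrile F3. Hydrogenolysis of the C–Br bond (H2, Pd/C, Et3N, EtOAc, rt) comes back to the route at 9.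

Step 11. Conjugate addition at the hindered, fully substituted α-carbon may be slower than base-induced polymerisation or methoxide addition of the captodative enone, and the aldehyde may be consumed by hydroxide side reactions. The fallback sets out from 12 and replaces enolate catalysis by stoichiometric enamine activation (Stork enamine annulation). Condensation of 12 with pyrrolidine (4 Å molecular sieves, toluene, rt) should give 1-{[(7R,8S,9R)-9-(tert-butyldimethylsilyloxy)-2,3,4-trimethoxy-7,8-dimethyl-6,7,8,9-tetrahydro-5H-benzo[7]annulen-5-ylidene]methyl}pyrrolidine F4. This neutral enamine is combined with 16 in MeCN and the adduct is hydrolysed with aqueous AcOH/NaOAc buffer, which comes back to the route at Michael adduct 17. Compound 17 is then closed to 19 with KOH in MeOH as in the second half of step 11.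

Step 7. Facial selectivity may be poor if catalyst control is opposed by the intrinsic bias of the ring (mismatched pairing), so that hydride also arrives anti to the C8 methyl. The fallback sets out from 9 and uses substrate control followed by inversion. LiBH(s-Bu)3 (THF, −78 °C) should deliver hydride anti to the C8 methyl and give (7R,8S,9S)-9-hydroxy-2,3,4-trimethoxy-7,8-dimethyl-6,7,8,9-tetrahydro-5H-benzo[7]annulene-5-carbonitrile F5. Mitsunobu displacement (4-nitrobenzoic acid, PPh3, DIAD, toluene, 0 °C) inverts C9 and gives (7R,8S,9R)-5-cyano-2,3,4-trimethoxy-7,8-dimethyl-6,7,8,9-tetrahydro-5H-benzo[7]annulen-9-yl 4-nitrobenzoate F6. Methanolysis (K2CO3, MeOH, rt) comes back to the route at 10.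

**Further compounds**

F1 | step 6 | (2S,3R)-5-(5-bromo-2,3,4-trimethoxyphenyl)-5-cyano-2,3-dimethylpentanoic acid | N#CC(C[C@@H](C)[C@H](C)C(=O)O)c1cc(Br)c(OC)c(OC)c1OC
F2 | step 6 | (2S,3R)-5-(5-bromo-2,3,4-trimethoxyphenyl)-5-cyano-2,3-dimethylpentanoyl chloride | N#CC(C[C@@H](C)[C@H](C)C(Cl)=O)c1cc(Br)c(OC)c(OC)c1OC
F3 | step 6 | (7R,8S)-1-bromo-2,3,4-trimethoxy-7,8-dimethyl-9-oxo-6,7,8,9-tetrahydro-5H-benzo[7]annulene-5-carbonitrile | N#CC1C[C@@H](C)[C@H](C)C(=O)c2c(Br)c(OC)c(OC)c(OC)c21
F4 | step 11 | 1-{[(7R,8S,9R)-9-(tert-butyldimethylsilyloxy)-2,3,4-trimethoxy-7,8-dimethyl-6,7,8,9-tetrahydro-5H-benzo[7]annulen-5-ylidene]methyl}pyrrolidine | C(=C1C[C@@H](C)[C@H](C)[C@@H](O[Si](C)(C)C(C)(C)C)c2cc(OC)c(OC)c(OC)c21)N1CCCC1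
F5 | step 7 | (7R,8S,9S)-9-hydroxy-2,3,4-trimethoxy-7,8-dimethyl-6,7,8,9-tetrahydro-5H-benzo[7]annulene-5-carbonitrile | N#CC1C[C@@H](C)[C@H](C)[C@H](O)c2cc(OC)c(OC)c(OC)c21
F6 | step 7 | (7R,8S,9R)-5-cyano-2,3,4-trimethoxy-7,8-dimethyl-6,7,8,9-tetrahydro-5H-benzo[7]annulen-9-yl 4-nitrobenzoate | N#CC1C[C@@H](C)[C@H](C)[C@@H](OC(=O)c3ccc(cc3)[N+](=O)[O-])c2cc(OC)c(OC)c(OC)c21
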